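The easy step is the balance of X with E, which is kept while Z and X turn into Z.X and E returns.

    X + E ⇌ X.E, settled at all times (K1 = 5.9 L mol⁻¹)
    Z + X + E → Z.X + E, rate k2*[Z]*[X]*[E]/(1 + ([Z]/sat2)) (sat2 = 0.77 M, k2 = 18000 L² mol⁻² s⁻¹)

Z 0.30 M; X 0.180 M; E 0.17 mM

1. factor on the rate of making Z.X when 5.0% of the Z are converted if E is charged twice over
2. factor on the rate when 5.0% of the Z are converted if E is charged at 1.5 mM instead

When 5.0% of the Z has reacted, an equal amount of X has gone, so 0.917 of the X charge remains outside Z.X. The rate law counts free E, so the useful number is the fraction of the catalyst charged that stands as E at that moment. For the flask as charged, this free share is 0.507, from the balance constant 5.9 L mol⁻¹ and the X remaining.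

The first way takes the free share and free X as unchanged by the catalyst charge. The rate then follows the charge, giving 2 for the doubled flask and 8.82 for the 1.5 mM flask. The second way counts the X held in X.E, an off-cycle form of the catalyst. X.E holds 0.0508% of the remaining X in the flask as charged and 0.448% in the 1.5 mM flask. In the 1.5 mM flask that loss of free X lowers the rate, while the reckoned free share rises slightly to 0.508. With 0.507 for the flask as charged and 0.507 for the doubled flask, the factors become 2.00 and 8.81. The two ways agree closely, and the first cheats by just 0.202% on the 1.5 mM flask.

The forecast gives 2 and 8.806, holding that “free E is a nearly fixed fraction (about half) of the total at the same conversion”.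

The simulation gives 2.00 and 8.81. In the flask as charged, 5.0% of the Z is converted at 0.271 s, and Z.X is then made at 3.19 M min⁻¹. A run of that flask without the association of X and E reaches 1.97 times that rate. That multiple is the inverse of the free share, 1.97. For the 1.5 mM flask, the reckoned free share is 0.508, and the simulated factor puts the rate at 28.1 M min⁻¹.

The numbers come from no measurement; the run is a simulation.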